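## Retrosynthetic overview

1. Hydroazulene numbering is used: ring A = C1–C2–C3–C3a–C8a, ring B = C3a–C4–C5–C6–C7–C8–C8a. The end game is a substrate-controlled 1,2-reduction of a C7 enone, preceded by acylation of the C4 hydroxyl and a C3-OH-directed reduction of a ring-B ene-1,4-dione.
2. The key disconnection is C6–C7 at the saturated 1,4-dione level. Both carbons are acceptors (an enone β-carbon and an aldehyde carbon). They are joined by polarity reversal through an acyl radical made by photocatalytic hydrogen-atom abstraction, in a 7-endo closure of a monocyclic keto aldehyde.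
3. The enabling feature lies in ring B, where the oxygen-bearing C4 and C7 stand 1,4 to each other across C5=C6 (a dissonant ene-1,4-dioxygen unit). They sit on trans-vicinal arms at C3a and at the quaternary C8a of ring A, which holds the two chain ends close.
4. Ring A is bought as 3-methylcyclopent-2-enone. Its stereotriad is relayed from C8a (catalytic enantioselective conjugate addition) to C3a (aldol anti to a bulky, removable 1-silylvinyl group) to C3 (isopropyl addition anti to the C3a arm).
5. Ring order: ring A is present from the start, and ring B is the only ring closed and the last one.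

Key step: step 6

Remark: side-chain carbons of the monocyclic compounds carry the numbers they will have in ring B. Centres that are later made planar (carbinol C4 in 8–11, silyl-bearing C8 in 10–12, C6 in 14) are carried as epimer mixtures and left undefined in the SMILES.

## Route

Step 1
Reactants: 1 ethynyltrimethylsilane; 2 3-methylcyclopent-2-en-1-one
Product: 5 (S)-3-methyl-3-[1-(trimethylsilyl)ethenyl]cyclopent-1-en-1-yl acetate, via vinylalane 3 (not isolated), via aluminium enolate 4 (not isolated)
Conditions: 1, iBu2AlH, hexane/THF, 55 °C; then 2, Cu(OTf)2 (cat.), chiral sulfonate-bearing imidazolinium salt (NHC precursor, cat.), THF, −15 °C; then Ac2O, 0 °C to rt; H2O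
Reagents that add atoms: acetic anhydride CC(=O)OC(C)=O
Why: Hydroalumination puts aluminium on the silicon-bearing carbon, and the copper–NHC-catalysed enantioselective conjugate addition of such silyl-substituted vinylalanes to β-substituted cyclopentenones is a close precedent for the quaternary C8a, whose configuration is set by the ligand (enantiomer chosen for S), while O-acetylation stores the regiodefined enolate.

Step 2
Reactants: 5 (S)-3-methyl-3-[1-(trimethylsilyl)ethenyl]cyclopent-1-en-1-yl acetate; 6 (E)-but-2-enal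
Product: 8 (2S,3S)-2-[(E)-1-hydroxybut-2-en-1-yl]-3-methyl-3-[1-(trimethylsilyl)ethenyl]cyclopentan-1-one, via lithium enolate 7 (not isolated)
Conditions: MeLi (2 equiv), THF, 0 °C; then 6, −78 °C; H2O
Reagents that add atoms: none
Why: Cleavage of the enol acetate with methyllithium releases the enolate only towards C3a, and its aldol addition occurs on the ring face opposite the very bulky 1-silylvinyl group, which sets C3a trans to the future C8 arm; the carbinol centre is left uncontrolled because step 5 oxidises it.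

Step 3
Reactants: 8 (2S,3S)-2-[(E)-1-hydroxybut-2-en-1-yl]-3-methyl-3-[1-(trimethylsilyl)ethenyl]cyclopentan-1-one
Product: 9 (1R,2S,3S)-2-[(E)-1-hydroxybut-2-en-1-yl]-3-methyl-1-(propan-2-yl)-3-[1-(trimethylsilyl)ethenyl]cyclopentan-1-ol
Conditions: iPrMgCl (excess), LaCl3·2LiCl, THF, −78 to 0 °C; H2O
Reagents that add atoms: isopropylmagnesium chloride CC(C)[Mg]Cl
Why: The lanthanum-promoted Grignard 1,2-addition suppresses enolisation and β-hydride reduction, and the nucleophile enters from the α face, anti to the vicinal C3a side chain and to the pseudoaxial C8a methyl group, so the C3 hydroxyl ends up cis to the side chain.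

Step 4
Reactants: 9 (1R,2S,3S)-2-[(E)-1-hydroxybut-2-en-1-yl]-3-methyl-1-(propan-2-yl)-3-[1-(trimethylsilyl)ethenyl]cyclopentan-1-ol
Product: 11 (1R,2S,3S)-3-[2-hydroxy-1-(trimethylsilyl)ethyl]-2-[(E)-1-hydroxybut-2-en-1-yl]-3-methyl-1-(propan-2-yl)cyclopentan-1-ol, via organoborane 10 (not isolated)
Conditions: 9-BBN (excess), THF, rt to 50 °C; then NaOH, H2O2, 0 °C
Reagents that add atoms: hydrogen peroxide OO
Why: In this hydroboration–oxidation, 9-BBN strongly prefers the terminal 1,1-disubstituted vinylsilane over the internal E-alkene and places boron on the CH2 terminus; the new silyl-bearing centre is irrelevant.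

Step 5
Reactants: 11 (1R,2S,3S)-3-[2-hydroxy-1-(trimethylsilyl)ethyl]-2-[(E)-1-hydroxybut-2-en-1-yl]-3-methyl-1-(propan-2-yl)cyclopentan-1-ol
Product: 13 2-[(1R,2R,3R)-2-[(E)-but-2-enoyl]-3-hydroxy-1-methyl-3-(propan-2-yl)cyclopentyl]acetaldehyde, via silyl aldehyde 12 (not isolated)
Conditions: Dess–Martin periodinane (2.5 equiv), wet CH2Cl2, 0 °C to rt; then silica gel, H2O
Reagents that add atoms: none
Why: Dess–Martin oxidation converts the primary and the allylic secondary alcohol while the tertiary alcohol is inert, the α-silyl aldehyde loses silicon by hydrolytic protodesilylation, and C3a, now α to a ketone, already has the thermodynamically preferred configuration (acyl group trans to isopropyl and hydrogen-bonded to the cis C3 hydroxyl).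

Step 6
Reactants: 13 2-[(1R,2R,3R)-2-[(E)-but-2-enoyl]-3-hydroxy-1-methyl-3-(propan-2-yl)cyclopentyl]acetaldehyde
Product: 14 (3R,3aR,8aR)-3-hydroxy-6,8a-dimethyl-3-(propan-2-yl)octahydroazulene-4,7-dione
Conditions: (nBu4N)4[W10O32] (cat.), MeCN (high dilution), 390 nm LED, Ar, rt
Reagents that add atoms: none
Why: Excited decatungstate abstracts the weak, hydridic formyl C–H of 13, the nucleophilic acyl radical at C7 adds to the electron-poor β-carbon C6 of the butenoyl arm, and the α-keto radical at C5 takes the hydrogen back from the reduced polyoxometalate, so the step is a redox-neutral, reagent-free isomerisation that joins two acceptor carbons (a radical Stetter-type polarity reversal). The closest known reaction types are the decatungstate-photocatalysed intermolecular hydroacylation of enones with aliphatic aldehydes and the tin-hydride 7-endo cyclisations of acyl radicals made from selenoesters. Ring B closes in the 7-endo-trig mode, because the alternative 6-exo attack at C5 would hit the electron-rich α-carbon and give an unstabilised secondary radical, so polarity matching secures the regiochemistry. The only new stereocentre, C6, is not controlled and need not be, since step 7 makes it planar, while C3, C3a and C8a are untouched and the trans ring fusion is inherited from the trans arms of ring A. Chemoselective hydrogen abstraction is secured by the substrate, whose other C–H bonds are stronger, hindered or deactivated by neighbouring carbonyl and hydroxyl groups, and decarbonylation is slow because it would give a primary neopentyl-type radical. The quaternary C8a (gem-disubstituent effect) and high dilution favour cyclisation over intermolecular addition.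

Step 7
Reactants: 14 (3R,3aR,8aR)-3-hydroxy-6,8a-dimethyl-3-(propan-2-yl)octahydroazulene-4,7-dione
Product: 15 (3R,3aR,8aR)-3-hydroxy-6,8a-dimethyl-3-(propan-2-yl)-1,2,3,3a,8,8a-hexahydroazulene-4,7-dione
Conditions: IBX, 4-methoxypyridine N-oxide, DMSO, rt
Reagents that add atoms: none
Why: In this IBX dehydrogenation of ketones, C5–C6 is the only place where either ketone can be desaturated because C3 and C8a carry no hydrogen, and the N-oxide additive allows room temperature so that the β-hydroxy ketone should neither dehydrate nor undergo retro-aldol cleavage.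

Step 8
Reactants: 15 (3R,3aR,8aR)-3-hydroxy-6,8a-dimethyl-3-(propan-2-yl)-1,2,3,3a,8,8a-hexahydroazulene-4,7-dione
Product: 16 (3R,3aS,4S,8aR)-3,4-dihydroxy-6,8a-dimethyl-3-(propan-2-yl)-2,3,3a,4,8,8a-hexahydroazulen-7(1H)-one
Conditions: Me4NBH(OAc)3, MeCN/AcOH, −30 °C; H2O
Reagents that add atoms: none
Why: In this Saksena–Evans hydroxyl-directed reduction, the β-oriented C3 hydroxyl binds boron and delivers hydride intramolecularly to the β face of the neighbouring C4 ketone only, which gives the α (S) alcohol and leaves the remote C7 enone untouched.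

Step 9
Reactants: 16 (3R,3aS,4S,8aR)-3,4-dihydroxy-6,8a-dimethyl-3-(propan-2-yl)-2,3,3a,4,8,8a-hexahydroazulen-7(1H)-one; 17 4-methoxybenzoyl chloride
Product: 18 (3R,3aS,4S,8aR)-3-hydroxy-6,8a-dimethyl-7-oxo-3-(propan-2-yl)-1,2,3,3a,4,7,8,8a-octahydroazulen-4-yl 4-methoxybenzoate
Conditions: pyridine, DMAP (cat.), CH2Cl2, rt
Reagents that add atoms: none
Why: DMAP-catalysed acylation selects the secondary allylic C4 alcohol because the tertiary C3 hydroxyl is too hindered to react.

Step 10
Reactants: 18 (3R,3aS,4S,8aR)-3-hydroxy-6,8a-dimethyl-7-oxo-3-(propan-2-yl)-1,2,3,3a,4,7,8,8a-octahydroazulen-4-yl 4-methoxybenzoate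
Product: 19 (3R,3aS,4S,7R,8aR)-3,7-dihydroxy-6,8a-dimethyl-3-(propan-2-yl)-1,2,3,3a,4,7,8,8a-octahydroazulen-4-yl 4-methoxybenzoate
Conditions: NaBH4, CeCl3·7H2O, MeOH, −78 °C
Reagents that add atoms: none
Why: The Luche 1,2-reduction spares the ester and the alkene, and hydride should approach the C7 carbonyl from the α face because the axial C8a methyl group shields the β face of the trans-fused ring B, which gives the β (R) alcohol.

## Compound list

1 | ethynyltrimethylsilane | C#C[Si](C)(C)C | starting material
2 | 3-methylcyclopent-2-en-1-one | CC1=CC(=O)CC1 | starting material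
3 | diisobutyl[1-(trimethylsilyl)ethenyl]aluminium | C=C([Si](C)(C)C)[Al](CC(C)C)CC(C)C | intermediate
4 | diisobutylaluminium (S)-3-methyl-3-[1-(trimethylsilyl)ethenyl]cyclopent-1-en-1-olate | C=C([Si](C)(C)C)[C@@]1(C)CCC(O[Al](CC(C)C)CC(C)C)=C1 | intermediate
5 | (S)-3-methyl-3-[1-(trimethylsilyl)ethenyl]cyclopent-1-en-1-yl acetate | C=C([Si](C)(C)C)[C@@]1(C)CCC(OC(C)=O)=C1 | intermediate
6 | (E)-but-2-enal | C/C=C/C=O | starting material
7 | lithium (S)-3-methyl-3-[1-(trimethylsilyl)ethenyl]cyclopent-1-en-1-olate | C=C([Si](C)(C)C)[C@@]1(C)CCC(O[Li])=C1 | intermediate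
8 | (2S,3S)-2-[(E)-1-hydroxybut-2-en-1-yl]-3-methyl-3-[1-(trimethylsilyl)ethenyl]cyclopentan-1-one | C=C([Si](C)(C)C)[C@@]1(C)CCC(=O)[C@@H]1C(O)/C=C/C | intermediate
9 | (1R,2S,3S)-2-[(E)-1-hydroxybut-2-en-1-yl]-3-methyl-1-(propan-2-yl)-3-[1-(trimethylsilyl)ethenyl]cyclopentan-1-ol | C=C([Si](C)(C)C)[C@@]1(C)CC[C@@](O)(C(C)C)[C@@H]1C(O)/C=C/C | intermediate
10 | B-alkyl-9-borabicyclo[3.3.1]nonane adduct of 9 (boron on the terminal CH2 of the former vinylsilane) | C[Si](C)(C)C(CB1C2CCCC1CCC2)[C@@]1(C)CC[C@@](O)(C(C)C)[C@@H]1C(O)/C=C/C | intermediate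
11 | (1R,2S,3S)-3-[2-hydroxy-1-(trimethylsilyl)ethyl]-2-[(E)-1-hydroxybut-2-en-1-yl]-3-methyl-1-(propan-2-yl)cyclopentan-1-ol | C[Si](C)(C)C(CO)[C@@]1(C)CC[C@@](O)(C(C)C)[C@@H]1C(O)/C=C/C | intermediate
12 | 2-[(1S,2R,3R)-2-[(E)-but-2-enoyl]-3-hydroxy-1-methyl-3-(propan-2-yl)cyclopentyl]-2-(trimethylsilyl)acetaldehyde | C[Si](C)(C)C(C=O)[C@@]1(C)CC[C@@](O)(C(C)C)[C@@H]1C(=O)/C=C/C | intermediate
13 | 2-[(1R,2R,3R)-2-[(E)-but-2-enoyl]-3-hydroxy-1-methyl-3-(propan-2-yl)cyclopentyl]acetaldehyde | O=CC[C@@]1(C)CC[C@@](O)(C(C)C)[C@@H]1C(=O)/C=C/C | intermediate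
14 | (3R,3aR,8aR)-3-hydroxy-6,8a-dimethyl-3-(propan-2-yl)octahydroazulene-4,7-dione | O=C1CC(C)C(=O)C[C@@]2(C)CC[C@@](O)(C(C)C)[C@H]12 | intermediate
15 | (3R,3aR,8aR)-3-hydroxy-6,8a-dimethyl-3-(propan-2-yl)-1,2,3,3a,8,8a-hexahydroazulene-4,7-dione | O=C1C=C(C)C(=O)C[C@@]2(C)CC[C@@](O)(C(C)C)[C@H]12 | intermediate
16 | (3R,3aS,4S,8aR)-3,4-dihydroxy-6,8a-dimethyl-3-(propan-2-yl)-2,3,3a,4,8,8a-hexahydroazulen-7(1H)-one | O[C@H]1C=C(C)C(=O)C[C@@]2(C)CC[C@@](O)(C(C)C)[C@H]12 | intermediate
17 | 4-methoxybenzoyl chloride | COc1ccc(cc1)C(=O)Cl | starting material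
18 | (3R,3aS,4S,8aR)-3-hydroxy-6,8a-dimethyl-7-oxo-3-(propan-2-yl)-1,2,3,3a,4,7,8,8a-octahydroazulen-4-yl 4-methoxybenzoate | COc1ccc(C(=O)O[C@H]2C=C(C)C(=O)C[C@@]3(C)CC[C@@](O)(C(C)C)[C@H]23)cc1 | intermediate
19 | (3R,3aS,4S,7R,8aR)-3,7-dihydroxy-6,8a-dimethyl-3-(propan-2-yl)-1,2,3,3a,4,7,8,8a-octahydroazulen-4-yl 4-methoxybenzoate | COc1ccc(C(=O)O[C@H]2C=C(C)[C@H](O)C[C@@]3(C)CC[C@@](O)(C(C)C)[C@H]23)cc1 | target

## Step count and risks

Total step count: 10. Longest linear sequence: 10 steps (fully linear, no protecting groups).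

**Step 6.** The 7-endo closure onto a β-methyl-substituted enone may be too slow. The acyl radical could then be returned to the aldehyde, lose CO or add intermolecularly. The catalyst could also abstract other hydrogens, or the tertiary alcohol could add to the enone.
- The fallback closes ring B at C5=C6 by metathesis. It sets out from 11 and comes back at 15.
- Chemoselective oxidation of the primary alcohol of 11 (TEMPO, PhI(OAc)2), with loss of silicon on work-up, should give the hydroxy aldehyde F1.
- Excess isopropenylmagnesium bromide adds to it to give the acyclic triol F2.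
- Ring-closing metathesis with the second-generation Grubbs catalyst expels propene and gives the bicyclic triol F3.
- Dess–Martin oxidation of both allylic alcohols of F3 then leads to 15.

**Step 2.** Bond formation at the enolate carbon next to the quaternary centre may be sluggish. That would allow reversal of the aldol, proton transfer that scrambles the enolate, or incomplete facial selectivity.
- The fallback uses the smallest electrophile and builds the arm later. It sets out from 7 (made from 5) and comes back at 9.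
- Gaseous formaldehyde traps 7 to give the hydroxymethyl ketone F4.
- iPrMgCl with LaCl3·2LiCl gives the diol F5.
- Selective oxidation of the primary alcohol (TEMPO, PhI(OAc)2) gives the β-hydroxy aldehyde F6, whose formyl-bearing C3a can equilibrate trans to the isopropyl group.
- (E)-Prop-1-enylmagnesium bromide then adds to F6 to give 9.

**Step 10.** Facial selectivity at C7 may be poor with the small hydride reagent, with attack from the β face competing.
- The fallback inverts the centre instead of selecting for it. It sets out from 18 and comes back at 19.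
- The undesired C7 epimer F7 from the reduction of 18 is subjected to Mitsunobu inversion (4-nitrobenzoic acid, PPh3, DIAD) to give the mixed diester F8.
- The activated nitrobenzoate of F8 is cleaved selectively (K2CO3, MeOH, 0 °C) in the presence of the hindered, electron-rich anisate to give 19.

## Further compounds

F1 | step 6 | 2-[(1R,2S,3R)-3-hydroxy-2-[(E)-1-hydroxybut-2-en-1-yl]-1-methyl-3-(propan-2-yl)cyclopentyl]acetaldehyde | O=CC[C@@]1(C)CC[C@@](O)(C(C)C)[C@@H]1C(O)/C=C/C
F2 | step 6 | (1R,2S,3R)-2-[(E)-1-hydroxybut-2-en-1-yl]-3-(2-hydroxy-3-methylbut-3-en-1-yl)-3-methyl-1-(propan-2-yl)cyclopentan-1-ol | C=C(C)C(O)C[C@@]1(C)CC[C@@](O)(C(C)C)[C@@H]1C(O)/C=C/C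
F3 | step 6 | (3R,3aS,8aR)-6,8a-dimethyl-3-(propan-2-yl)-1,2,3,3a,4,7,8,8a-octahydroazulene-3,4,7-triol (epimers at C4 and C7) | OC1C=C(C)C(O)C[C@@]2(C)CC[C@@](O)(C(C)C)[C@H]12
F4 | step 2 | (2S,3S)-2-(hydroxymethyl)-3-methyl-3-[1-(trimethylsilyl)ethenyl]cyclopentan-1-one | C=C([Si](C)(C)C)[C@@]1(C)CCC(=O)[C@@H]1CO
F5 | step 2 | (1R,2S,3S)-2-(hydroxymethyl)-3-methyl-1-(propan-2-yl)-3-[1-(trimethylsilyl)ethenyl]cyclopentan-1-ol | C=C([Si](C)(C)C)[C@@]1(C)CC[C@@](O)(C(C)C)[C@@H]1CO
F6 | step 2 | (1R,2R,5S)-2-hydroxy-5-methyl-2-(propan-2-yl)-5-[1-(trimethylsilyl)ethenyl]cyclopentane-1-carbaldehyde | C=C([Si](C)(C)C)[C@@]1(C)CC[C@@](O)(C(C)C)[C@@H]1C=O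
F7 | step 10 | (3R,3aS,4S,7S,8aR)-3,7-dihydroxy-6,8a-dimethyl-3-(propan-2-yl)-1,2,3,3a,4,7,8,8a-octahydroazulen-4-yl 4-methoxybenzoate | COc1ccc(C(=O)O[C@H]2C=C(C)[C@@H](O)C[C@@]3(C)CC[C@@](O)(C(C)C)[C@H]23)cc1
F8 | step 10 | (3R,3aS,4S,7R,8aR)-3-hydroxy-4-[(4-methoxybenzoyl)oxy]-6,8a-dimethyl-3-(propan-2-yl)-1,2,3,3a,4,7,8,8a-octahydroazulen-7-yl 4-nitrobenzoate | COc1ccc(C(=O)O[C@H]2C=C(C)[C@H](OC(=O)c3ccc([N+](=O)[O-])cc3)C[C@@]4(C)CC[C@@](O)(C(C)C)[C@H]24)cc1
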